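**Retrosynthetic overview**

1. Target 26 ← removal of six benzyl ethers ← Mizoroki–Heck disconnection of the chalcone Cβ–aryl bond into a ring D aryl bromide and a ring E aryl vinyl ketone.
2. Key disconnection: ring C is opened at O1–C8a and C4–C4a in one move, giving 3,5-bis(benzyloxy)benzyne (ring A) and an anti-aldol methyl ester whose C2 oxygen is masked as a trimethylsilyl ether.
3. Feature relied on: ring C sits on two neighbouring carbons of ring A (C8a carries O1, C4a carries the C4 carbonyl), and ring A is oxygenated at C5 and C7. A 3,5-dialkoxybenzyne gives exactly this pattern when an oxygen nucleophile adds and the resulting aryl anion is acylated.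
4. C2 (S) and C3 (R) come from an auxiliary-controlled anti-aldol between the ring D arylacetyl imide and 4-(benzyloxy)benzaldehyde (ring B).
5. Ring order: rings A, B, D and E enter as benzenoid building blocks; ring C is the only ring formed, in step 9.

Key step: step 9

Assumption: 3,5-bis(benzyloxy)phenol, 4-(benzyloxy)benzaldehyde and 2,4-bis(benzyloxy)benzaldehyde are taken as catalogue compounds; each is otherwise one O-benzylation away from phloroglucinol, 4-hydroxybenzaldehyde or 2,4-dihydroxybenzaldehyde.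

**Route**

Step 1
Reactants: 1 2-hydroxyphenylacetic acid
Product: 2 2-(5-bromo-2-hydroxyphenyl)acetic acid
Conditions: NBS (1.0 equiv), MeCN, −10 °C → rt
Reagents that add atoms: N-bromosuccinimide, O=C1CCC(=O)N1Br
Why: Electrophilic aromatic bromination in which the free hydroxyl sends the electrophile to its para position (C5), the only other strongly activated site (C3, ortho) being more hindered.

Step 2
Reactants: 2 2-(5-bromo-2-hydroxyphenyl)acetic acid
Product: 4 2-[2-(benzyloxy)-5-bromophenyl]acetic acid, via benzyl ester 3 (not isolated)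
Conditions: BnBr (2.3 equiv), K2CO3, DMF, 60 °C; then 2 M NaOH, MeOH, 50 °C; HCl to pH 2
Reagents that add atoms: benzyl bromide, BrCc1ccccc1; sodium hydroxide, [Na+].[OH-]
Why: Williamson etherification of the phenoxide with concurrent O-alkylation of the carboxylate, then saponification of the benzyl ester in the same pot, should leave only the aryl benzyl ether.

Step 3
Reactants: 4 2-[2-(benzyloxy)-5-bromophenyl]acetic acid; 5 (S)-4-benzyloxazolidin-2-one
Product: 7 (S)-4-benzyl-3-{2-[2-(benzyloxy)-5-bromophenyl]acetyl}oxazolidin-2-one, via mixed anhydride 6 (not isolated)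
Conditions: PivCl, Et3N, THF, −20 → 0 °C; then LiCl, 5, rt
Reagents that add atoms: none
Why: N-acylation of the oxazolidinone through the mixed pivalic anhydride, which is attacked at the less hindered arylacetyl carbonyl, is the standard way to load this auxiliary.

Step 4
Reactants: 7 (S)-4-benzyl-3-{2-[2-(benzyloxy)-5-bromophenyl]acetyl}oxazolidin-2-one; 8 4-(benzyloxy)benzaldehyde
Product: 10 (S)-4-benzyl-3-{(2R,3S)-2-[2-(benzyloxy)-5-bromophenyl]-3-[4-(benzyloxy)phenyl]-3-hydroxypropanoyl}oxazolidin-2-one, via silyl ether 9 (not isolated)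
Conditions: MgCl2 (20 mol%), Et3N (2 equiv), TMSCl (1.5 equiv), EtOAc, rt; then TFA (cat.), MeOH, 0 °C
Reagents that add atoms: none
Why: Evans MgCl2-catalysed anti-aldol, in which soft enolisation gives the chelated Z magnesium enolate, the non-enolisable aldehyde adds through a boat-like transition state to the enolate face opposite the C4 benzyl group of the auxiliary (setting C2 as R and C3 as S, anti), and in situ O-silylation of the aldolate makes the addition irreversible and turns the magnesium over.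

Step 5
Reactants: 10 (S)-4-benzyl-3-{(2R,3S)-2-[2-(benzyloxy)-5-bromophenyl]-3-[4-(benzyloxy)phenyl]-3-hydroxypropanoyl}oxazolidin-2-one
Product: 11 methyl (2R,3S)-2-[2-(benzyloxy)-5-bromophenyl]-3-[4-(benzyloxy)phenyl]-3-hydroxypropanoate
Conditions: MeMgBr (2.5 equiv) in MeOH/CH2Cl2 (forms MeOMgBr), 0 °C; then sat. aq NH4Cl
Reagents that add atoms: methanol (delivered as MeOMgBr), CO
Why: Transesterification of the imide by magnesium methoxide cleaves the exocyclic acyl–nitrogen bond at 0 °C while the chelated magnesium aldolate resists retro-aldol cleavage, so neither stereocentre should be touched and the auxiliary is recovered.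

Step 6
Reactants: 11 methyl (2R,3S)-2-[2-(benzyloxy)-5-bromophenyl]-3-[4-(benzyloxy)phenyl]-3-hydroxypropanoate
Product: 12 methyl (2R,3S)-2-[2-(benzyloxy)-5-bromophenyl]-3-[4-(benzyloxy)phenyl]-3-[(trimethylsilyl)oxy]propanoate
Conditions: TMSCl, imidazole, CH2Cl2, 0 °C
Reagents that add atoms: chlorotrimethylsilane, C[Si](C)(C)Cl
Why: O-silylation of the secondary alcohol with a weak base masks the alkoxide as a fluoride-labile ether without enolising the α-aryl ester.

Step 7
Reactants: 13 3,5-bis(benzyloxy)phenol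
Product: 14 2-bromo-3,5-bis(benzyloxy)phenol
Conditions: NBS (1.0 equiv), i-Pr2NH (10 mol%), CH2Cl2, −78 → 0 °C
Reagents that add atoms: N-bromosuccinimide, O=C1CCC(=O)N1Br
Why: Amine-catalysed electrophilic bromination of a phenol favours the position ortho to the hydroxyl, the two ortho sites are equivalent, and any para (C4) isomer should be separable by chromatography.

Step 8
Reactants: 14 2-bromo-3,5-bis(benzyloxy)phenol
Product: 17 3,5-bis(benzyloxy)-2-(trimethylsilyl)phenyl trifluoromethanesulfonate, via silyl ether 15 (not isolated), via lithium phenoxide 16 (not isolated)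
Conditions: HMDS, THF, 65 °C, concentrate; n-BuLi, THF, −78 °C; then Tf2O, −78 °C
Reagents that add atoms: hexamethyldisilazane, C[Si](C)(C)N[Si](C)(C)C; triflic anhydride, O=S(=O)(OS(=O)(=O)C(F)(F)F)C(F)(F)F
Why: O-silylation, bromine–lithium exchange and the 1,3 oxygen-to-carbon silyl shift that follows (retro-Brook rearrangement) give a lithium 2-silylphenoxide that is triflated in the same flask, the standard route to ortho-silylaryl triflates.

Step 9
Reactants: 12 methyl (2R,3S)-2-[2-(benzyloxy)-5-bromophenyl]-3-[4-(benzyloxy)phenyl]-3-[(trimethylsilyl)oxy]propanoate; 17 3,5-bis(benzyloxy)-2-(trimethylsilyl)phenyl trifluoromethanesulfonate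
Product: 21 (2S,3R)-5,7-bis(benzyloxy)-3-[2-(benzyloxy)-5-bromophenyl]-2-[4-(benzyloxy)phenyl]chroman-4-one, via aryne 18 (not isolated), via caesium alkoxide 19 (not isolated), via aryl anion 20 (not isolated)
Conditions: CsF (4 equiv), 18-crown-6 (1 equiv), 17 (1.6 equiv), THF, −20 °C → rt; then AcOH, −20 °C
Reagents that add atoms: none
Why: Proposed new method: fluoride removes the O-silyl group of 12 to give caesium alkoxide 19 and, by attack on the C-silyl group of 17 with loss of triflate, releases aryne 18; the alkoxide adds to the aryne carbon remote from the neighbouring benzyloxy group, so the new O1–C8a bond leaves aryl anion 20 at C4a, stabilised inductively by the C5 oxygen, and this anion attacks the methyl ester to form C4–C4a with loss of methoxide. The closest known reactions are the fluoride-triggered annulation of arynes with methyl salicylates to xanthones and aryne insertions that end in acyl transfer to the aryl anion; what is new is an aliphatic aldolate as the nucleophile. Ring C closes by 6-exo-trig acyl substitution. No stereocentre is formed: C2 takes no part in bond making and keeps its S configuration, while C3 is carried over from the aldol and, being α to the new ketone, would in any case settle in the 2,3-trans diequatorial arrangement. Regioselectivity is secured by the distortion of the 3-alkoxyaryne; the chemoselectivity needed is acyl capture ahead of retro-aldol cleavage of 19, of proton transfer from C3–H and of ring opening by the released methoxide. This is helped by slow heterogeneous fluoride release, excess 17, low temperature, THF (not a proton source for the aryl anion) and the acetic acid quench.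

Step 10
Reactants: 22 2,4-bis(benzyloxy)benzaldehyde
Product: 23 1-[2,4-bis(benzyloxy)phenyl]prop-2-en-1-ol (racemic)
Conditions: CH2=CHMgBr (1.3 equiv), THF, −20 °C; then sat. aq NH4Cl
Reagents that add atoms: vinylmagnesium bromide, C=C[Mg]Br
Why: Grignard 1,2-addition to the aldehyde gives the allylic alcohol, whose racemic carbinol centre is removed in the next step.

Step 11
Reactants: 23 1-[2,4-bis(benzyloxy)phenyl]prop-2-en-1-ol
Product: 24 1-[2,4-bis(benzyloxy)phenyl]prop-2-en-1-one
Conditions: MnO2 (activated, 15 equiv), CH2Cl2, rt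
Reagents that add atoms: none
Why: MnO2 oxidation is selective for the doubly activated benzylic and allylic alcohol and gives the aryl vinyl ketone under neutral conditions that should not polymerise it.

Step 12
Reactants: 21 (2S,3R)-5,7-bis(benzyloxy)-3-[2-(benzyloxy)-5-bromophenyl]-2-[4-(benzyloxy)phenyl]chroman-4-one; 24 1-[2,4-bis(benzyloxy)phenyl]prop-2-en-1-one
Product: 25 (2S,3R)-5,7-bis(benzyloxy)-3-{2-(benzyloxy)-5-[(E)-3-(2,4-bis(benzyloxy)phenyl)-3-oxoprop-1-en-1-yl]phenyl}-2-[4-(benzyloxy)phenyl]chroman-4-one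
Conditions: [Pd(P(t-Bu)3)2] (5 mol%), Cy2NMe (1.3 equiv), 24 (1.8 equiv), BHT (cat.), 1,4-dioxane, 35 °C
Reagents that add atoms: none
Why: Mizoroki–Heck reaction in which the aryl bromide adds oxidatively to zerovalent palladium carrying the bulky electron-rich phosphine, the vinyl ketone inserts syn at its terminal carbon and syn β-hydride elimination gives the E-enone, while the hindered amine near room temperature should leave the base-sensitive C2 and C3 centres alone.

Step 13
Reactants: 25 (2S,3R)-5,7-bis(benzyloxy)-3-{2-(benzyloxy)-5-[(E)-3-(2,4-bis(benzyloxy)phenyl)-3-oxoprop-1-en-1-yl]phenyl}-2-[4-(benzyloxy)phenyl]chroman-4-one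
Product: 26 (2S,3R)-3-{5-[(E)-3-(2,4-dihydroxyphenyl)-3-oxoprop-1-en-1-yl]-2-hydroxyphenyl}-5,7-dihydroxy-2-(4-hydroxyphenyl)chroman-4-one
Conditions: BCl3 (1 M in CH2Cl2, 15 equiv), C6HMe5 (20 equiv), CH2Cl2, −78 → −40 °C; then MeOH
Reagents that add atoms: none
Why: Lewis acid debenzylation with BCl3 and pentamethylbenzene as a non-coordinating benzyl cation scavenger should cleave all six aryl benzyl ethers at low temperature without reducing or alkylating the enone, which hydrogenolysis would not spare.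

**Compound list**

1 | 2-hydroxyphenylacetic acid | OC(=O)Cc1ccccc1O | starting material
2 | 2-(5-bromo-2-hydroxyphenyl)acetic acid | OC(=O)Cc1cc(Br)ccc1O | intermediate
3 | benzyl 2-[2-(benzyloxy)-5-bromophenyl]acetate | O=C(OCc1ccccc1)Cc1cc(Br)ccc1OCc1ccccc1 | intermediate
4 | 2-[2-(benzyloxy)-5-bromophenyl]acetic acid | OC(=O)Cc1cc(Br)ccc1OCc1ccccc1 | intermediate
5 | (S)-4-benzyloxazolidin-2-one | O=C1N[C@@H](Cc2ccccc2)CO1 | starting material
6 | 2-[2-(benzyloxy)-5-bromophenyl]acetic pivalic anhydride | CC(C)(C)C(=O)OC(=O)Cc1cc(Br)ccc1OCc1ccccc1 | intermediate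
7 | (S)-4-benzyl-3-{2-[2-(benzyloxy)-5-bromophenyl]acetyl}oxazolidin-2-one | O=C(Cc1cc(Br)ccc1OCc1ccccc1)N1C(=O)OC[C@@H]1Cc1ccccc1 | intermediate
8 | 4-(benzyloxy)benzaldehyde | O=Cc1ccc(OCc2ccccc2)cc1 | starting material
9 | (S)-4-benzyl-3-{(2R,3S)-2-[2-(benzyloxy)-5-bromophenyl]-3-[4-(benzyloxy)phenyl]-3-[(trimethylsilyl)oxy]propanoyl}oxazolidin-2-one | O=C(N1C(=O)OC[C@@H]1Cc1ccccc1)[C@H](c1cc(Br)ccc1OCc1ccccc1)[C@H](O[Si](C)(C)C)c1ccc(OCc2ccccc2)cc1 | intermediate
10 | (S)-4-benzyl-3-{(2R,3S)-2-[2-(benzyloxy)-5-bromophenyl]-3-[4-(benzyloxy)phenyl]-3-hydroxypropanoyl}oxazolidin-2-one | O=C(N1C(=O)OC[C@@H]1Cc1ccccc1)[C@H](c1cc(Br)ccc1OCc1ccccc1)[C@H](O)c1ccc(OCc2ccccc2)cc1 | intermediate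
11 | methyl (2R,3S)-2-[2-(benzyloxy)-5-bromophenyl]-3-[4-(benzyloxy)phenyl]-3-hydroxypropanoate | COC(=O)[C@H](c1cc(Br)ccc1OCc1ccccc1)[C@H](O)c1ccc(OCc2ccccc2)cc1 | intermediate
12 | methyl (2R,3S)-2-[2-(benzyloxy)-5-bromophenyl]-3-[4-(benzyloxy)phenyl]-3-[(trimethylsilyl)oxy]propanoate | COC(=O)[C@H](c1cc(Br)ccc1OCc1ccccc1)[C@H](O[Si](C)(C)C)c1ccc(OCc2ccccc2)cc1 | intermediate
13 | 3,5-bis(benzyloxy)phenol | Oc1cc(OCc2ccccc2)cc(OCc2ccccc2)c1 | starting material
14 | 2-bromo-3,5-bis(benzyloxy)phenol | Oc1cc(OCc2ccccc2)cc(OCc2ccccc2)c1Br | intermediate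
15 | [2-bromo-3,5-bis(benzyloxy)phenoxy]trimethylsilane | C[Si](C)(C)Oc1cc(OCc2ccccc2)cc(OCc2ccccc2)c1Br | intermediate
16 | lithium 3,5-bis(benzyloxy)-2-(trimethylsilyl)phenoxide | [Li+].[O-]c1cc(OCc2ccccc2)cc(OCc2ccccc2)c1[Si](C)(C)C | intermediate
17 | 3,5-bis(benzyloxy)-2-(trimethylsilyl)phenyl trifluoromethanesulfonate | C[Si](C)(C)c1c(OCc2ccccc2)cc(OCc2ccccc2)cc1OS(=O)(=O)C(F)(F)F | intermediate
18 | 3,5-bis(benzyloxy)benzyne | C1#CC(OCc2ccccc2)=CC(OCc2ccccc2)=C1 | intermediate
19 | caesium (1S,2R)-2-[2-(benzyloxy)-5-bromophenyl]-1-[4-(benzyloxy)phenyl]-3-methoxy-3-oxopropan-1-olate | [Cs+].COC(=O)[C@H](c1cc(Br)ccc1OCc1ccccc1)[C@H]([O-])c1ccc(OCc2ccccc2)cc1 | intermediate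
20 | aryl caesium adduct: C4a carbanion of methyl (2R,3S)-3-[3,5-bis(benzyloxy)phenoxy]-2-[2-(benzyloxy)-5-bromophenyl]-3-[4-(benzyloxy)phenyl]propanoate, the anion lying between the new ether oxygen and a benzyloxy group | [Cs+].COC(=O)[C@H](c1cc(Br)ccc1OCc1ccccc1)[C@H](OC1=CC(OCc2ccccc2)=CC(OCc2ccccc2)=[C-]1)c1ccc(OCc2ccccc2)cc1 | intermediate
21 | (2S,3R)-5,7-bis(benzyloxy)-3-[2-(benzyloxy)-5-bromophenyl]-2-[4-(benzyloxy)phenyl]chroman-4-one | Brc1ccc(OCc2ccccc2)c([C@H]2C(=O)c3c(OCc4ccccc4)cc(OCc4ccccc4)cc3O[C@@H]2c2ccc(OCc3ccccc3)cc2)c1 | intermediate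
22 | 2,4-bis(benzyloxy)benzaldehyde | O=Cc1ccc(OCc2ccccc2)cc1OCc1ccccc1 | starting material
23 | 1-[2,4-bis(benzyloxy)phenyl]prop-2-en-1-ol (racemic) | C=CC(O)c1ccc(OCc2ccccc2)cc1OCc1ccccc1 | intermediate
24 | 1-[2,4-bis(benzyloxy)phenyl]prop-2-en-1-one | C=CC(=O)c1ccc(OCc2ccccc2)cc1OCc1ccccc1 | intermediate
25 | (2S,3R)-5,7-bis(benzyloxy)-3-{2-(benzyloxy)-5-[(E)-3-(2,4-bis(benzyloxy)phenyl)-3-oxoprop-1-en-1-yl]phenyl}-2-[4-(benzyloxy)phenyl]chroman-4-one | O=C(/C=C/c1ccc(OCc2ccccc2)c([C@H]2C(=O)c3c(OCc4ccccc4)cc(OCc4ccccc4)cc3O[C@@H]2c2ccc(OCc3ccccc3)cc2)c1)c1ccc(OCc2ccccc2)cc1OCc1ccccc1 | intermediate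
26 | (2S,3R)-3-{5-[(E)-3-(2,4-dihydroxyphenyl)-3-oxoprop-1-en-1-yl]-2-hydroxyphenyl}-5,7-dihydroxy-2-(4-hydroxyphenyl)chroman-4-one | O=C(/C=C/c1ccc(O)c([C@H]2C(=O)c3c(O)cc(O)cc3O[C@@H]2c2ccc(O)cc2)c1)c1ccc(O)cc1O | target

**Step count and risk**

Total steps: 13. Longest linear sequence: 9 steps (steps 1, 2, 3, 4, 5, 6, 9, 12, 13).

Steps most likely to fail:

Step 9 (proposed new method). The caesium aldolate may fragment by retro-aldol before it meets the aryne. The aryl anion may be quenched by the acidic C3–H instead of being acylated, leaving an uncyclised aryl ether. The released methoxide may open ring C by β-elimination and so erode C2.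
Fallback, by known chemistry: it sets out from acid 4 and phenol 13 and returns at 21. Friedel–Crafts C-acylation of 13 with 4 in BF3·OEt2 at 70 °C, ortho to the free hydroxyl through the boron chelate, should give the deoxybenzoin 1-[2,4-bis(benzyloxy)-6-hydroxyphenyl]-2-[2-(benzyloxy)-5-bromophenyl]ethan-1-one F1. Piperidine-catalysed Knoevenagel condensation of F1 with aldehyde 8 in refluxing EtOH, with oxa-Michael closure in the same pot, should give the racemic 2,3-trans-5,7-bis(benzyloxy)-3-[2-(benzyloxy)-5-bromophenyl]-2-[4-(benzyloxy)phenyl]chroman-4-one F2 under thermodynamic control. Preparative chromatography on a chiral stationary phase then separates the (2S,3R) enantiomer, which is 21.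

Step 12. The amine or traces of free phosphine may start polymerisation of the vinyl ketone. If the coupling is slow, prolonged contact with base may open ring C by retro-oxa-Michael reaction and scramble C2.
Fallback: it sets out from aldehyde 22 and bromide 21 and returns at 25, replacing the Heck coupling by a base-free Stille coupling. (E)-2-(Tributylstannyl)vinyllithium, made from (E)-1,2-bis(tributylstannyl)ethene and n-BuLi in THF at −78 °C, is added to 22 to give (E)-1-[2,4-bis(benzyloxy)phenyl]-3-(tributylstannyl)prop-2-en-1-ol F3. MnO2 oxidation gives (E)-1-[2,4-bis(benzyloxy)phenyl]-3-(tributylstannyl)prop-2-en-1-one F4. Coupling of F4 with 21 (Pd2(dba)3, AsPh3, CuI, DMF, 50 °C, no base) should give 25 with the E geometry carried over from the stannane.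

Step 4. The stabilised arylacetyl enolate and the electron-rich aldehyde may react sluggishly and reversibly, giving poor anti selectivity or poor facial selectivity.
Fallback: it sets out from imide 7 and returns at 21, replacing the anti-aldol by a boron-mediated syn-aldol and relying on thermodynamic control at C3. Bu2BOTf and i-Pr2NEt in CH2Cl2 (−78 → 0 °C), then aldehyde 8 and oxidative work-up, should give the syn adduct (S)-4-benzyl-3-{(2S,3S)-2-[2-(benzyloxy)-5-bromophenyl]-3-[4-(benzyloxy)phenyl]-3-hydroxypropanoyl}oxazolidin-2-one F5, which already has the required S configuration at the carbinol carbon. Methanolysis as in step 5 gives methyl (2S,3S)-2-[2-(benzyloxy)-5-bromophenyl]-3-[4-(benzyloxy)phenyl]-3-hydroxypropanoate F6. Silylation as in step 6 gives methyl (2S,3S)-2-[2-(benzyloxy)-5-bromophenyl]-3-[4-(benzyloxy)phenyl]-3-[(trimethylsilyl)oxy]propanoate F7. Annulation with 17 under the conditions of step 9 gives the 2,3-cis compound (2S,3S)-5,7-bis(benzyloxy)-3-[2-(benzyloxy)-5-bromophenyl]-2-[4-(benzyloxy)phenyl]chroman-4-one F8. Epimerisation at the acidic C3 (DBU, 10 mol%, CH2Cl2, 0 °C) should then give the more stable 2,3-trans isomer 21.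

**Further compounds**

F1 | step 9 | 1-[2,4-bis(benzyloxy)-6-hydroxyphenyl]-2-[2-(benzyloxy)-5-bromophenyl]ethan-1-one | O=C(Cc1cc(Br)ccc1OCc1ccccc1)c1c(O)cc(OCc2ccccc2)cc1OCc1ccccc1
F2 | step 9 | racemic 2,3-trans-5,7-bis(benzyloxy)-3-[2-(benzyloxy)-5-bromophenyl]-2-[4-(benzyloxy)phenyl]chroman-4-one (1:1 mixture of 21 and its enantiomer) | Brc1ccc(OCc2ccccc2)c([C@H]2C(=O)c3c(OCc4ccccc4)cc(OCc4ccccc4)cc3O[C@@H]2c2ccc(OCc3ccccc3)cc2)c1.Brc1ccc(OCc2ccccc2)c([C@@H]2C(=O)c3c(OCc4ccccc4)cc(OCc4ccccc4)cc3O[C@H]2c2ccc(OCc3ccccc3)cc2)c1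
F3 | step 12 | (E)-1-[2,4-bis(benzyloxy)phenyl]-3-(tributylstannyl)prop-2-en-1-ol (racemic) | CCCC[Sn](CCCC)(CCCC)/C=C/C(O)c1ccc(OCc2ccccc2)cc1OCc1ccccc1
F4 | step 12 | (E)-1-[2,4-bis(benzyloxy)phenyl]-3-(tributylstannyl)prop-2-en-1-one | CCCC[Sn](CCCC)(CCCC)/C=C/C(=O)c1ccc(OCc2ccccc2)cc1OCc1ccccc1
F5 | step 4 | (S)-4-benzyl-3-{(2S,3S)-2-[2-(benzyloxy)-5-bromophenyl]-3-[4-(benzyloxy)phenyl]-3-hydroxypropanoyl}oxazolidin-2-one | O=C(N1C(=O)OC[C@@H]1Cc1ccccc1)[C@@H](c1cc(Br)ccc1OCc1ccccc1)[C@H](O)c1ccc(OCc2ccccc2)cc1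
F6 | step 4 | methyl (2S,3S)-2-[2-(benzyloxy)-5-bromophenyl]-3-[4-(benzyloxy)phenyl]-3-hydroxypropanoate | COC(=O)[C@@H](c1cc(Br)ccc1OCc1ccccc1)[C@H](O)c1ccc(OCc2ccccc2)cc1
F7 | step 4 | methyl (2S,3S)-2-[2-(benzyloxy)-5-bromophenyl]-3-[4-(benzyloxy)phenyl]-3-[(trimethylsilyl)oxy]propanoate | COC(=O)[C@@H](c1cc(Br)ccc1OCc1ccccc1)[C@H](O[Si](C)(C)C)c1ccc(OCc2ccccc2)cc1
F8 | step 4 | (2S,3S)-5,7-bis(benzyloxy)-3-[2-(benzyloxy)-5-bromophenyl]-2-[4-(benzyloxy)phenyl]chroman-4-one | Brc1ccc(OCc2ccccc2)c([C@@H]2C(=O)c3c(OCc4ccccc4)cc(OCc4ccccc4)cc3O[C@@H]2c2ccc(OCc3ccccc3)cc2)c1
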